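The lactone (O1, C2 carbonyl, C4 carbinol, C6) is opened at O1–C6 and the side chain is cut at C8–C9. Once C7=C8 is a vinyl group, the quaternary C6 sits at the end of a C6–C7–C8 allyl unit five atoms from the C2 carboxylate oxygen, so a chiral palladium catalyst can tell its two faces apart. In one operation the key step forms the O1–C6 bond, the six-membered ring and the C6 stereocentre. Its precursor is an open-chain 3-hydroxy acid with the C4 centre already fixed (asymmetric epoxidation) and a geometrically pure (E)-allylic methyl carbonate (syn-carboalumination); the C9–C18 chain follows by alkyl–alkyl cross-coupling.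

Key step: step 10

Assumption: lactone numbering (O1, C2 … C6, chain from C7) is used for all intermediates; the sense of induction of the ligand for a tethered carboxylate has no direct calibration, so the enantiomer that favours 15 over its C6 epimer is meant.

Remark: (6S) in the vinyl lactone 15 and (6R) in the target describe the same spatial arrangement at C6; only the priority of vinyl against the ring CH2 changes.

Step 1
Reactants: 1 tert-butyl(but-3-yn-1-yloxy)dimethylsilane
Product: 4 (2E)-5-[(tert-butyldimethylsilyl)oxy]-3-methylpent-2-en-1-ol, via alkenylalane 2 (not isolated), via lithium alanate 3 (not isolated)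
Conditions: Me3Al (2.5 equiv), Cp2ZrCl2 (0.25 equiv), CH2Cl2, 0 °C to rt; then hexane/THF, n-BuLi, −78 °C; (CH2O)n, −78 °C to rt; aqueous potassium sodium tartrate
Reagents that add atoms: trimethylaluminium C[Al](C)C; formaldehyde (from paraformaldehyde) C=O
Why: Zirconium-catalysed carboalumination (Negishi carboalumination) adds methyl and aluminium syn across the terminal alkyne with aluminium on the terminal carbon, and the derived alanate attacks formaldehyde with retention at the alkenyl carbon, so only the E trisubstituted alkene should form.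

Step 2
Reactants: 4 (2E)-5-[(tert-butyldimethylsilyl)oxy]-3-methylpent-2-en-1-ol
Product: 5 [(2S,3S)-3-{2-[(tert-butyldimethylsilyl)oxy]ethyl}-3-methyloxiran-2-yl]methanol
Conditions: Ti(OiPr)4 (10 mol%), L-(+)-diethyl tartrate (12 mol%), t-BuOOH, 4 Å molecular sieves, CH2Cl2, −20 °C
Reagents that add atoms: tert-butyl hydroperoxide CC(C)(C)OO
Why: Sharpless asymmetric epoxidation of an (E)-3-methylalk-2-en-1-ol, in which the titanium L-(+)-tartrate complex delivers oxygen to the face that gives the (2S,3S)-epoxide and so sets the carbon that becomes C4.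

Step 3
Reactants: 5 [(2S,3S)-3-{2-[(tert-butyldimethylsilyl)oxy]ethyl}-3-methyloxiran-2-yl]methanol
Product: 6 (3R)-5-[(tert-butyldimethylsilyl)oxy]-3-methylpentane-1,3-diol
Conditions: NaAlH2(OCH2CH2OMe)2, THF, 0 °C; aqueous potassium sodium tartrate
Reagents that add atoms: none
Why: Regioselective reductive opening of a 2,3-epoxy alcohol, in which the alkoxide-bound aluminium hydride delivers hydride to C2 while the fully substituted C3 keeps its C–O bond, so the tertiary carbinol configuration is retained in the 1,3-diol.

Step 4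
Reactants: 6 (3R)-5-[(tert-butyldimethylsilyl)oxy]-3-methylpentane-1,3-diol
Product: 7 (3S)-5-[(tert-butyldimethylsilyl)oxy]-3-hydroxy-3-methylpentanal
Conditions: TEMPO (10 mol%), PhI(OAc)2 (1.1 equiv), CH2Cl2, rt
Reagents that add atoms: none
Why: Oxoammonium (TEMPO/PhI(OAc)2) oxidation is selective for the primary alcohol and stops at the aldehyde when water is absent, while the tertiary alcohol and the silyl ether are inert.

Step 5
Reactants: 7 (3S)-5-[(tert-butyldimethylsilyl)oxy]-3-hydroxy-3-methylpentanal
Product: 8 (3R)-1-[(tert-butyldimethylsilyl)oxy]-3-methylhex-5-yn-3-ol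
Conditions: dimethyl (1-diazo-2-oxopropyl)phosphonate, K2CO3, MeOH, 0 °C
Reagents that add atoms: dimethyl (1-diazo-2-oxopropyl)phosphonate CC(=O)C(=[N+]=[N-])P(=O)(OC)OC
Why: Seyferth–Gilbert homologation in its Ohira–Bestmann form, in which methanolysis of the reagent frees the diazomethylphosphonate anion that olefinates the aldehyde, and loss of N2 with a 1,2-hydrogen shift gives the terminal alkyne under base mild enough, when kept cold, for the aldol-type hydroxy aldehyde.

Step 6
Reactants: 8 (3R)-1-[(tert-butyldimethylsilyl)oxy]-3-methylhex-5-yn-3-ol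
Product: 11 (2E,5R)-7-[(tert-butyldimethylsilyl)oxy]-3,5-dimethylhept-2-ene-1,5-diol, via alkenylalane alkoxide 9 (not isolated), via lithium alanate 10 (not isolated)
Conditions: Me3Al (3.5 equiv), Cp2ZrCl2 (0.5 equiv), CH2Cl2, 0 °C to rt (no heating); then hexane/THF, n-BuLi, −78 °C; (CH2O)n, −78 °C to rt; aqueous potassium sodium tartrate
Reagents that add atoms: trimethylaluminium C[Al](C)C; formaldehyde (from paraformaldehyde) C=O
Why: Negishi carboalumination as in step 1 with the tertiary hydroxyl carried as its dimethylaluminium alkoxide, where syn addition with aluminium on the terminal carbon and capture of formaldehyde with retention fix the E geometry of the C5–C6(CH3)=C7–C8 unit and the C4 centre is not involved.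

Step 7
Reactants: 11 (2E,5R)-7-[(tert-butyldimethylsilyl)oxy]-3,5-dimethylhept-2-ene-1,5-diol
Product: 12 (2E,5R)-7-[(tert-butyldimethylsilyl)oxy]-5-hydroxy-3,5-dimethylhept-2-en-1-yl methyl carbonate
Conditions: ClCO2Me, pyridine, CH2Cl2, 0 °C
Reagents that add atoms: methyl chloroformate COC(=O)Cl
Why: Acylation of the unhindered primary allylic alcohol by a chloroformate under pyridine, conditions under which the tertiary C4 hydroxyl does not react.

Step 8
Reactants: 12 (2E,5R)-7-[(tert-butyldimethylsilyl)oxy]-5-hydroxy-3,5-dimethylhept-2-en-1-yl methyl carbonate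
Product: 13 (2E,5R)-5,7-dihydroxy-3,5-dimethylhept-2-en-1-yl methyl carbonate
Conditions: HF·pyridine, pyridine, THF, 0 °C to rt
Reagents that add atoms: none
Why: Fluoride-driven cleavage of the primary tert-butyldimethylsilyl ether under buffered, non-basic conditions that leave the allylic carbonate and the tertiary alcohol untouched.

Step 9
Reactants: 13 (2E,5R)-5,7-dihydroxy-3,5-dimethylhept-2-en-1-yl methyl carbonate
Product: 14 (3R,5E)-3-hydroxy-7-[(methoxycarbonyl)oxy]-3,5-dimethylhept-5-enoic acid
Conditions: TEMPO (20 mol%), PhI(OAc)2 (2.5 equiv), MeCN/H2O (1:1), rt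
Reagents that add atoms: water O
Why: TEMPO/PhI(OAc)2 oxidation in aqueous acetonitrile takes the primary alcohol through the aldehyde hydrate to the carboxylic acid, and neither the tertiary alcohol, the trisubstituted alkene nor the carbonate is oxidised.

Step 10
Reactants: 14 (3R,5E)-3-hydroxy-7-[(methoxycarbonyl)oxy]-3,5-dimethylhept-5-enoic acid
Product: 15 (4R,6S)-6-ethenyl-4-hydroxy-4,6-dimethyloxan-2-one
Conditions: Pd2(dba)3·CHCl3 (2.5 mol%), N,N'-(trans-cyclohexane-1,2-diyl)bis[2-(diphenylphosphino)benzamide] (7.5 mol%, the enantiomer that leads to the 6S lactone), degassed CH2Cl2 (0.02 M), 0 °C, quenched as soon as 14 is consumed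
Reagents that add atoms: none
Why: Proposed new method: zerovalent palladium ionises the primary allylic carbonate of 14 with loss of CO2, the methoxide set free takes the carboxylic acid proton, and the C2 carboxylate attacks the 1,1-disubstituted C6 terminus of the C6–C7–C8 allyl anti to the metal, which forms O1–C6. The closest known reaction type is palladium-catalysed asymmetric allylic substitution by oxygen nucleophiles (phenols, hydrogen carbonate) at a 1,1-disubstituted allyl terminus with this ligand class, which gives tertiary C–O centres, whereas a tethered carboxylate closing a lactone in this way is without precedent. The six-membered lactone closes in 6-exo mode, because attack at C8 from the syn allyl would need an eight-membered ring holding an E alkene. The C6 stereocentre is set by the chiral ligand: the two allyl faces exchange through the sigma-complex at unsubstituted C8 faster than the ring closes (the free acid slows closure), so the ligand pocket decides which diastereomeric complex cyclises, and the fixed C4 centre turns a facial error into a separable diastereomer. The step needs branched regioselectivity, facial selectivity, chemoselectivity and kinetic control, and these rest on the tether length, on the single E geometry (one syn/anti allyl isomer), on the neutral tertiary C4 hydroxyl being unable to reach C8 from that isomer, and on dilution, low temperature and an early quench before the tertiary allylic lactone re-ionises.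

Step 11
Reactants: 16 non-8-yn-1-ol
Product: 17 9-bromonon-1-yne
Conditions: CBr4, PPh3, CH2Cl2, 0 °C
Reagents that add atoms: tetrabromomethane BrC(Br)(Br)Br
Why: Appel reaction, in which the alkoxyphosphonium ion formed from the primary alcohol is displaced by bromide in an SN2 step and the terminal alkyne is a spectator.

Step 12
Reactants: 17 9-bromonon-1-yne; 18 benzyl bromide
Product: 21 [(2E)-10-bromodec-2-en-1-yl]benzene, via alkenylzirconocene chloride 19 (not isolated), via alkenylzinc chloride 20 (not isolated)
Conditions: Cp2Zr(H)Cl (1.1 equiv), THF, rt; ZnCl2 (1.1 equiv), 0 °C; then 18, Pd(PPh3)4 (3 mol%), rt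
Reagents that add atoms: none
Why: Hydrozirconation adds Zr–H syn to the terminal alkyne with the metal on the terminal carbon, and transmetalation to zinc followed by Negishi coupling with the benzylic bromide keeps that E geometry, while the unactivated primary alkyl bromide adds oxidatively neither to the zirconium hydride nor to triphenylphosphine-ligated zerovalent palladium at room temperature.

Step 13
Reactants: 15 (4R,6S)-6-ethenyl-4-hydroxy-4,6-dimethyloxan-2-one; 21 [(2E)-10-bromodec-2-en-1-yl]benzene
Product: 23 (4R,6R)-4-hydroxy-4,6-dimethyl-6-[(10E)-12-phenyldodec-10-en-1-yl]oxan-2-one (trisphaerolide A), via alkylborane 22 (not isolated)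
Conditions: 9-BBN (1.2 equiv), THF, 0 °C to rt; then K3PO4·H2O (1.3 equiv), 21 (1.3 equiv), Pd(OAc)2 (4 mol%), PCy3 (8 mol%), THF, rt; pH 6 buffer work-up
Reagents that add atoms: none
Why: Anti-Markovnikov hydroboration puts boron on the terminal C8 of the vinyl group, and the B-alkyl-9-BBN then couples with the primary alkyl bromide in an alkyl–alkyl Suzuki–Miyaura reaction under Pd(OAc)2/PCy3/K3PO4·H2O, which runs at room temperature, tolerates esters and alkenes and touches neither stereocentre.

Compound list
1 | tert-butyl(but-3-yn-1-yloxy)dimethylsilane | C#CCCO[Si](C)(C)C(C)(C)C | starting material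
2 | {(1E)-4-[(tert-butyldimethylsilyl)oxy]-2-methylbut-1-en-1-yl}dimethylalane | C[Al](C)/C=C(\C)CCO[Si](C)(C)C(C)(C)C | intermediate
3 | lithium butyl{(1E)-4-[(tert-butyldimethylsilyl)oxy]-2-methylbut-1-en-1-yl}dimethylalanate | [Li+].CCCC[Al-](C)(C)/C=C(\C)CCO[Si](C)(C)C(C)(C)C | intermediate
4 | (2E)-5-[(tert-butyldimethylsilyl)oxy]-3-methylpent-2-en-1-ol | OC/C=C(\C)CCO[Si](C)(C)C(C)(C)C | intermediate
5 | [(2S,3S)-3-{2-[(tert-butyldimethylsilyl)oxy]ethyl}-3-methyloxiran-2-yl]methanol | OC[C@@H]1O[C@@]1(C)CCO[Si](C)(C)C(C)(C)C | intermediate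
6 | (3R)-5-[(tert-butyldimethylsilyl)oxy]-3-methylpentane-1,3-diol | OCC[C@@](C)(O)CCO[Si](C)(C)C(C)(C)C | intermediate
7 | (3S)-5-[(tert-butyldimethylsilyl)oxy]-3-hydroxy-3-methylpentanal | O=CC[C@@](C)(O)CCO[Si](C)(C)C(C)(C)C | intermediate
8 | (3R)-1-[(tert-butyldimethylsilyl)oxy]-3-methylhex-5-yn-3-ol | C#CC[C@@](C)(O)CCO[Si](C)(C)C(C)(C)C | intermediate
9 | E-alkenyldimethylalane from 8 with the C4 oxygen as its dimethylaluminium alkoxide | C[Al](C)/C=C(\C)C[C@@](C)(O[Al](C)C)CCO[Si](C)(C)C(C)(C)C | intermediate
10 | lithium butyl(alkenyl)dimethylalanate from 9 | [Li+].CCCC[Al-](C)(C)/C=C(\C)C[C@@](C)(O[Al](C)C)CCO[Si](C)(C)C(C)(C)C | intermediate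
11 | (2E,5R)-7-[(tert-butyldimethylsilyl)oxy]-3,5-dimethylhept-2-ene-1,5-diol | OC/C=C(\C)C[C@@](C)(O)CCO[Si](C)(C)C(C)(C)C | intermediate
12 | (2E,5R)-7-[(tert-butyldimethylsilyl)oxy]-5-hydroxy-3,5-dimethylhept-2-en-1-yl methyl carbonate | COC(=O)OC/C=C(\C)C[C@@](C)(O)CCO[Si](C)(C)C(C)(C)C | intermediate
13 | (2E,5R)-5,7-dihydroxy-3,5-dimethylhept-2-en-1-yl methyl carbonate | COC(=O)OC/C=C(\C)C[C@@](C)(O)CCO | intermediate
14 | (3R,5E)-3-hydroxy-7-[(methoxycarbonyl)oxy]-3,5-dimethylhept-5-enoic acid | OC(=O)C[C@](C)(O)C/C(C)=C/COC(=O)OC | intermediate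
15 | (4R,6S)-6-ethenyl-4-hydroxy-4,6-dimethyloxan-2-one | C[C@]1(O)CC(=O)O[C@](C)(C=C)C1 | intermediate
16 | non-8-yn-1-ol | C#CCCCCCCCO | starting material
17 | 9-bromonon-1-yne | C#CCCCCCCCBr | intermediate
18 | benzyl bromide | BrCc1ccccc1 | starting material
19 | [(1E)-9-bromonon-1-en-1-yl]chlorobis(cyclopentadienyl)zirconium (cyclopentadienyl drawn sigma-bonded) | BrCCCCCCC/C=C/[Zr](Cl)(C1C=CC=C1)C1C=CC=C1 | intermediate
20 | [(1E)-9-bromonon-1-en-1-yl]zinc chloride | BrCCCCCCC/C=C/[Zn]Cl | intermediate
21 | [(2E)-10-bromodec-2-en-1-yl]benzene | BrCCCCCCC/C=C/Cc1ccccc1 | intermediate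
22 | (4R,6R)-6-[2-(9-borabicyclo[3.3.1]nonan-9-yl)ethyl]-4-hydroxy-4,6-dimethyloxan-2-one | C[C@]1(O)CC(=O)O[C@](C)(CCB2C3CCCC2CCC3)C1 | intermediate
23 | (4R,6R)-4-hydroxy-4,6-dimethyl-6-[(10E)-12-phenyldodec-10-en-1-yl]oxan-2-one (trisphaerolide A) | C[C@]1(O)CC(=O)O[C@](C)(CCCCCCCCC/C=C/Cc2ccccc2)C1 | target

Total step count: 13. Longest linear sequence: 11 steps (steps 1 to 10, then step 13).

Steps most likely to fail

Step 10. The ring closure may run with poor facial selectivity at C6, or the tertiary allylic lactone may re-ionise and drift to linear esters, dienes or oligomers. The fallback sets C6 by reagent-controlled epoxidation instead, using known reactions only. Setting out from 11, a second Sharpless asymmetric epoxidation (Ti(OiPr)4, L-(+)-diethyl tartrate, t-BuOOH) should give [(2S,3S)-3-{(2S)-4-[(tert-butyldimethylsilyl)oxy]-2-hydroxy-2-methylbutyl}-3-methyloxiran-2-yl]methanol F1, whose quaternary epoxide carbon already has the C6 configuration. Iodination of the primary alcohol (I2, PPh3, imidazole) would give (2S)-4-[(tert-butyldimethylsilyl)oxy]-1-[(2S,3R)-3-(iodomethyl)-2-methyloxiran-2-yl]-2-methylbutan-2-ol F2. Zinc dust in ethanol would open it reductively to the tertiary vinyl carbinol (3S,5S)-7-[(tert-butyldimethylsilyl)oxy]-3,5-dimethylhept-1-ene-3,5-diol F3. HF·pyridine would then give (3S,5S)-3,5-dimethylhept-6-ene-1,3,5-triol F4. TEMPO/PhI(OAc)2 in CH2Cl2 would oxidise the primary alcohol and the lactol that follows, which comes back to the route at 15.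

Step 13. Transmetalation of the hydroxyl-bearing alkylborane may be slow, so that beta-hydride elimination at alkylpalladium, protodeboronation or base-induced opening of the lactone take over. The fallback reverses the polarity and avoids base. Setting out from 15, hydroboration with 9-BBN and oxidation with NaBO3 would give (4R,6R)-4-hydroxy-6-(2-hydroxyethyl)-4,6-dimethyloxan-2-one F5, and I2/PPh3/imidazole would give (4R,6S)-4-hydroxy-6-(2-iodoethyl)-4,6-dimethyloxan-2-one F6. Bromide 21 would be turned by zinc dust (catalytic I2, N,N-dimethylacetamide) into [(8E)-10-phenyldec-8-en-1-yl]zinc bromide F7. An alkyl–alkyl Negishi coupling of F6 with F7 (Ni(cod)2, a bis(oxazolinyl)pyridine ligand, N,N-dimethylacetamide, rt) comes back to the route at the target 23.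

Step 5. Carbonate in methanol may cleave the tertiary hydroxy aldehyde by retro-aldol fragmentation before it is homologated. The fallback is a Corey–Fuchs sequence, in which no carbonyl group is exposed to base. Setting out from 7, dibromo-olefination (CBr4, PPh3, Et3N, CH2Cl2, 0 °C) would give (3R)-6,6-dibromo-1-[(tert-butyldimethylsilyl)oxy]-3-methylhex-5-en-3-ol F8. n-BuLi (THF, −78 °C) would convert it by bromine–lithium exchange and 1,2-shift into the alkyne, which comes back to the route at 8.

Further compounds
F1 | step 10 | [(2S,3S)-3-{(2S)-4-[(tert-butyldimethylsilyl)oxy]-2-hydroxy-2-methylbutyl}-3-methyloxiran-2-yl]methanol | OC[C@@H]1O[C@@]1(C)C[C@@](C)(O)CCO[Si](C)(C)C(C)(C)C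
F2 | step 10 | (2S)-4-[(tert-butyldimethylsilyl)oxy]-1-[(2S,3R)-3-(iodomethyl)-2-methyloxiran-2-yl]-2-methylbutan-2-ol | IC[C@@H]1O[C@@]1(C)C[C@@](C)(O)CCO[Si](C)(C)C(C)(C)C
F3 | step 10 | (3S,5S)-7-[(tert-butyldimethylsilyl)oxy]-3,5-dimethylhept-1-ene-3,5-diol | O[C@](C)(C=C)C[C@@](C)(O)CCO[Si](C)(C)C(C)(C)C
F4 | step 10 | (3S,5S)-3,5-dimethylhept-6-ene-1,3,5-triol | O[C@](C)(C=C)C[C@@](C)(O)CCO
F5 | step 13 | (4R,6R)-4-hydroxy-6-(2-hydroxyethyl)-4,6-dimethyloxan-2-one | C[C@]1(O)CC(=O)O[C@](C)(CCO)C1
F6 | step 13 | (4R,6S)-4-hydroxy-6-(2-iodoethyl)-4,6-dimethyloxan-2-one | C[C@]1(O)CC(=O)O[C@](C)(CCI)C1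
F7 | step 13 | [(8E)-10-phenyldec-8-en-1-yl]zinc bromide | Br[Zn]CCCCCCC/C=C/Cc1ccccc1
F8 | step 5 | (3R)-6,6-dibromo-1-[(tert-butyldimethylsilyl)oxy]-3-methylhex-5-en-3-ol | BrC(Br)=CC[C@@](C)(O)CCO[Si](C)(C)C(C)(C)C
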